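Which set-up leaves the most target from one and the same charge?

the same everywhere: protic impurity 10.5 mM; catalyst 2.1 mM

| flask | starting material | partner | second substrate | remark | time |
|---|---|---|---|---|---|
| zeta | 21 mM | 31.5 mM | 42 mM | run made earlier |  |
| gamma | 14 mM | 31.5 mM | 42 mM | run made earlier |  |
| epsilon | 32 mM | 31.5 mM | 42 mM | run made earlier |  |
| delta | 21 mM | 47 mM | 42 mM | run made earlier |  |
| Tuesday's | 21 mM | 31.5 mM | 42.0 mM | a single well-mixed tank run continuously and read at steady state, 4.0 h in it on average |  |
| Friday's | 21 mM | 31.5 mM | 42.0 mM | a tube with plug flow, the mixed feed as stated, residence time 4.0 h | 4.0 h |
| Saturday's | 21 mM | 31.5 mM | 42.0 mM | a closed flask charged with all of it at once and left for 4.0 h | 4.0 h |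
| Monday's | 21 mM | 31.5 mM | 42.0 mM (fed, over 3.20 h) | a stirred flask in which second substrate is dosed at a steady rate over 3.20 h without added volume, worked up at 4.0 h | 4.0 h |

1. the set-up with the highest amount of target at the outlet or at the end, in percent of the starting material put in ("none" if the first two lie within 2 percentage points) (Tuesday's / Friday's / Saturday's / Monday's / none)
2. amount of target at the outlet or at the end, in percent of the starting material put in, Tuesday's
3. amount of target at the outlet or at the end, in percent of the starting material put in, Friday's
4. amount of target at the outlet or at the end, in percent of the starting material put in, Saturday's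
5. amount of target at the outlet or at the end, in percent of the starting material put in, Monday's

- the stated concentrations are those of everything mixed, before any reaction; amounts are the same in each set-up
- reactions considered so far: starting material + protic impurity -> quenched substrate; catalyst + target -> catalyst + over-reaction product; second substrate + partner + catalyst -> catalyst + second product; starting material + partner + catalyst -> catalyst + target
- the feed brings no volume worth counting
- the earlier runs were made in a closed, stirred flask

| run | time / h | target / % | starting material / % |
|---|---|---|---|
| zeta | 0.667 | 14 | 75 |
| zeta | 1.33 | 26 | 62 |
| zeta | 2.00 | 34 | 48 |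
| zeta | 2.50 | 39 | 43 |
| gamma | 0.250 | 8 | 90 |
| gamma | 0.667 | 16 | 74 |
| gamma | 1.33 | 25 | 58 |
| gamma | 3.00 | 45 | 39 |
| epsilon | 0.833 | 18 | 67 |
| epsilon | 1.50 | 29 | 58 |
| epsilon | 2.50 | 36 | 46 |
| epsilon | 3.00 | 39 | 39 |
| delta | 0.833 | 24 | 60 |
| delta | 1.50 | 41 | 44 |
| delta | 2.50 | 50 | 29 |
| delta | 3.00 | 55 | 29 |

(readings scatter by 2 percentage points)

Starting material goes to target or to quenched substrate. Both steps are first order in it, so it cancels from their ratio. The catalyst returns after each cycle, so the ratio follows partner over protic impurity. The quantity to carry is the split (selectivity factor): target formed per starting material quenched, with the missing fraction read as quenched. Over zeta's last two readings it reads 2.03. Gamma and epsilon, charged with other amounts of starting material, read 2.12 and 1.88. But delta, with extra partner, reads 2.84. In powers of ten, the split reads 0.146 higher for a rise of 0.174 in partner, so within the scatter of these readings it goes with partner at close to the first power.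

Zeta's starting material falls to 43% at 2.50 h. A straight line in powers of ten carries that to 25.9% at 4.0 h. The split gives target a share of 67.0% of what is consumed, so this reckoning puts Saturday's flask at 49.6%, an estimate on the high side, since the line takes partner as constant. Friday's tube repeats that flask hour for hour. Tuesday's tank runs at outlet composition throughout. Monday's holds second substrate back, which spares partner, so its split should rise.

The forecast gives 31%, 45%, 45% and 48% in the order asked, with Monday's best on the ground that “Dosing keeps partner higher early on”, and its Saturday's figure stands under the one reckoned here.

The flask gives 31.8%, 44.7%, 44.7% and 48.6%, so Monday's is best. Monday's keeps 48% of its partner at the end, more than Saturday's 39%.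

    starting material + protic impurity → quenched substrate (k = 0.260 /M/min)
    catalyst + target → catalyst + over-reaction product (k = 0.0740 /M/min)
    second substrate + partner + catalyst → catalyst + second product (k = 26.0 /M²/min)
    starting material + partner + catalyst → catalyst + target (k = 81.0 /M²/min)

Monday's split comes out at 2.00, Saturday's at 1.79. For a flask like Monday's but with 130 mM of partner, zeta's reading scales to 8.37. With 0.77% of its starting material left, that split gives 88.6% target. That flask holds 85.9% target against 10.7% quenched substrate.

The runs come from a simulation with constants of no real substance, noise included.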